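    substrate + partner ⇌ target + released group (K1 = 0.302, k1 = 0.173 M⁻¹ min⁻¹, Ea1 = 65.0 kJ mol⁻¹, ΔH1 = 21.0 kJ mol⁻¹)
    partner + protic impurity → quenched reagent (k2 = 3.17 M⁻¹ min⁻¹, Ea2 = 41.0 kJ mol⁻¹)
    target ⇌ isomer of the product (K3 = 0.33, k3 = 0.00996 min⁻¹, Ea3 = 94.0 kJ mol⁻¹, ΔH3 = −38.0 kJ mol⁻¹)
    (constants at 5 °C)

| setting | south-east | south | south-west |
|---|---|---|---|
| substrate | 0.010 M | 0.010 M | 0.010 M |
| partner | 0.700 equiv | 0.700 equiv | 0.700 equiv |
| protic impurity | 0.500 mM | 0.500 mM | 0.500 mM |
| temperature | 5 °C | 35 °C | 20 °C |
| time | 2.5 d | 2.5 d | 2.5 d |

- at 5 °C the constants are as listed, elsewhere as the activation energies and enthalpies make them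

- which flask leads in amount of target, in percent of the substrate charged ("all alike" within 1.5 percentage points) (south-east / south / south-west / all alike)
- how much target is there at the end, in percent of the substrate charged: south-east
- how much target is there at the end, in percent of the substrate charged: south
- how much target is there at the end, in percent of the substrate charged: south-west

The ratio of 3.17 M⁻¹ min⁻¹ to 0.173 M⁻¹ min⁻¹, a selectivity factor of 18.3, says that at equal concentrations partner meets protic impurity faster than it meets substrate. The second step has no way back, so I strike 0.500 mM from the 7.00 mM of partner charged, which leaves a net c(partner) of 6.50 mM. That is less than c(substrate), so partner is the smaller charge of the first step.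

In south-east, at 5 °C, the impurity's half-life at that net partner is 33.6 min, short against the run, so the strike stands. The half-life of substrate there, by the forward step alone, is 0.428 d, which fits 5.84 times into 2.5 d. So I expect thermodynamic, not kinetic, control, and I assume the same of the warmer flasks.

In south-east the third step relaxes in 17.3 min, faster than that forward half-life of substrate, so target and isomer of the product share the extent of the first step, which equals c(released group). The square of that extent, over the product of remaining substrate and remaining net partner, then equals the lumped constant, the first equilibrium constant times one plus the third. In south this lumped constant is 0.780, and in south-east it is 0.402.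

Solving the quadratic gives an extent of 3.08 mM in south-east, hence 23.2% target. In south it gives 3.70 mM, hence 34.7% target. I do not reckon south-west, and place it between them.

The forecast gives 23.2% for south-east, 34.7% for south and 29.5% for south-west, puts south first, and states as its ground: “Warming favours target twice”.

The simulation gives 23.2% in south-east, 34.7% in south and 29.5% in south-west, so south leads. Released group in south stands at 0.00370 M after 2.50 d, beside my extent of 3.70 mM. A south flask with 1.94 mM of protic impurity has a net partner of 5.06 mM. With 0.780 its extent is 3.17 mM, so its target is 29.7%, which is 5 percentage points below 34.7%. The simulated flask at that charge has moved by 5 percentage points.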